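Begin with an easy step, which is to set the charge of X against the constant Kh in the denominator of the first step.

    X + L → Z + L, rate k1*[X]^2.5*[L]/(1 + ([X]/Kh1)^2.5) (Kh1 = 6.2 mM, k1 = 5.0 × 10⁵ M⁻²·⁵ s⁻¹, Ea1 = 20.0 kJ mol⁻¹)
    L → G (k2 = 7.1 × 10⁻⁸ s⁻¹, Ea2 = 253 kJ mol⁻¹)
    Z → E (k3 = 4.2 × 10⁻⁵ s⁻¹, Ea3 = 89.0 kJ mol⁻¹)
    (constants at 37 °C)

common to all: X 20 mM; L 9.5 × 10⁻⁴ mol%; time 40 h

|  | temperature |
|---|---|
| dawn | 12 °C |
| summer | −13 °C |
| autumn | 37 °C |

- all constants are for 37 °C and move with temperature by the activation energies

* which flask leads in amount of Z, in percent of the X charged ("all alike" within 1.5 percentage points) (dawn / summer / autumn / all alike)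
* how much Z is there at the end, in percent of the X charged: dawn
* how much Z is there at the end, in percent of the X charged: summer
* how much Z is there at the end, in percent of the X charged: autumn

The charge of 20 mM stands above Kh of 6.2 mM, and the fraction one over one plus Kh/cX raised to the power of the law then comes to 94.9%, so you start close to the limit where the powers of cX cancel and the rate no longer depends on cX, which is zero order. In that limit the rate is the rate constant times Kh to that power times cL, and with cL as the loading times the charge this gives 1.04 mM h⁻¹ at 37 °C, the temperature of autumn. Kh has no activation energy and stays as it is, while the rate constant of the first step is smaller in summer by a factor of 4.4, which leaves 0.233 mM h⁻¹, the ceiling rate of summer, the X turned over per hour there with cX far above Kh.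

The half-life of Z, 4.58 h at 37 °C, stretches in summer by a factor of 760 to 3480 h, far longer than the 40 h of the run, so in summer the X consumed can be counted as Z. The ceiling held for 40 h gives 46.6% of the charge, and the starting fraction brings that to 44.3%. The weak link is that fraction, because by this reckoning cX falls in summer to about 11.1 mM, where the fraction is 81.3%. Taking the mean of the two fractions, I commit to 41.1% for summer. In autumn the half-life of Z is shorter than the run, so I expect little Z there, and for dawn I give no figure by hand.

The forecast names dawn as the leader, with 65% for dawn, 42% for summer and 3.6% for autumn, on the grounds that “Z's breakdown is what separates the flasks”. Its summer figure lies 0.90 percentage points above mine.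

The simulation puts dawn in the lead with 65.0%, then summer with 41.9% and autumn with 3.76%. At 40.0 h summer still holds X 57.9% and E 0.171%, while autumn holds E 86.6%. Read the summer flask earlier, at 15 h, and the same ceiling gives 17.5% of the charge; by the reckoning cX then stands at about 16.7 mM, where the fraction is 92.2%, and the mean fraction brings the reckoning to 16.4%. That neighbouring flask holds Z 16.4% and X 84%.

The numbers stand for no real mixture.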